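**Strategy.** The 4-O-4 ether is cut into two flavan-3-ol halves that differ only at C2; both come from one aryl diazoacetate by enantiomeric C–H insertions. Everything rests on building the pyran ring of the ent-oritin half (O1, C2, C3, C4, C4a, C8a) from a five-membered 2,3-dihydrobenzofuran: the electron-rich ring A carbon C4a (ortho to O1, para to the 7-oxygen) migrates from C3 to the exocyclic CH2, which becomes C4, through a phenonium ion, while water enters at C3 with inversion. One operation thus delivers the 2,3-trans-flavan-3-ol. Its precursor is a trans-2-aryl-3-(mesyloxymethyl)-2,3-dihydrobenzofuran. The cis ether is closed later by silicon-tethered delivery.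

Key step: step 8

Abbreviations: TBS = tert-butyldimethylsilyl; Rh2(S-PTTL)4 = dirhodium tetrakis[N-phthaloyl-(S)-tert-leucinate], a dimer of divalent rhodium.

Remarks on the chemistry (assumptions):
- Rh2(S-PTTL)4 is assumed to give the (2R,3S)-cis ester 9 and Rh2(R-PTTL)4 its enantiomer 16. If the sense of induction is the opposite, the two catalyst antipodes are exchanged between steps 5 and 10.
- Compound 15 is drawn as the 3,4-cis epimer (alcohol entering anti to the 2-aryl group). Its C4 configuration does not matter, because C4 becomes planar again in step 15.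
- Step 12 is the same ring expansion as the key step, applied to the other half.

**Step 1**
Reactants: 1 2-(2,3,4-trimethoxyphenyl)acetic acid
Product: 3 6,7-dihydroxybenzofuran-2(3H)-one, via trihydroxy acid 2 (not isolated)
Conditions: BBr3, CH2Cl2, −78 °C to rt; H2O; then TsOH (cat.), toluene, reflux
Reagents that add atoms: none
Why: BBr3 cleaves the three aryl methyl ethers (Lewis-acid demethylation) and acid-catalysed lactonisation then masks only the oxygen ortho to the side chain, which differentiates it from the other two.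

**Step 2**
Reactants: 3 6,7-dihydroxybenzofuran-2(3H)-one
Product: 4 6,7-bis(TBS-oxy)benzofuran-2(3H)-one
Conditions: TBSCl, imidazole, DMF, 0 °C to rt
Reagents that add atoms: tert-butyldimethylsilyl chloride CC(C)(C)[Si](C)(C)Cl
Why: Standard silylation of the two free phenols should proceed cleanly, since the third oxygen is held in the lactone.

**Step 3**
Reactants: 4 6,7-bis(TBS-oxy)benzofuran-2(3H)-one; 5 [4-(TBS-oxy)phenyl]methanol
Product: 7 methyl 2-{3,4-bis(TBS-oxy)-2-[(4-TBS-oxyphenyl)methoxy]phenyl}acetate, via hydroxy ester 6 (not isolated)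
Conditions: MeOH, PPTS (cat.), 40 °C; evaporate; then 5, PPh3, DIAD, THF, 0 °C to rt
Reagents that add atoms: methanol CO
Why: Acid-catalysed methanolysis opens the strained aryl lactone to the methyl ester and frees only the ortho phenol, which is etherified by a Mitsunobu reaction under neutral conditions so that no phenoxide-induced silyl migration should occur.

**Step 4**
Reactants: 7 methyl 2-{3,4-bis(TBS-oxy)-2-[(4-TBS-oxyphenyl)methoxy]phenyl}acetate
Product: 8 methyl 2-diazo-2-{3,4-bis(TBS-oxy)-2-[(4-TBS-oxyphenyl)methoxy]phenyl}acetate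
Conditions: p-ABSA, DBU, MeCN, 0 °C to rt
Reagents that add atoms: 4-acetamidobenzenesulfonyl azide CC(=O)Nc1ccc(cc1)S(=O)(=O)N=[N+]=[N-]
Why: Regitz diazo transfer to the benzylic ester position should give the donor/acceptor diazo ester.

**Step 5**
Reactants: 8 methyl 2-diazo-2-{3,4-bis(TBS-oxy)-2-[(4-TBS-oxyphenyl)methoxy]phenyl}acetate
Product: 9 methyl (2R,3S)-6,7-bis(TBS-oxy)-2-(4-TBS-oxyphenyl)-2,3-dihydrobenzofuran-3-carboxylate (2,3-cis)
Conditions: Rh2(S-PTTL)4 (1 mol %), toluene, −60 °C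
Reagents that add atoms: none
Why: The rhodium carbenoid should insert into the benzylic ether C–H bond in a 1,5 sense (enantioselective intramolecular C–H insertion of an aryldiazoacetate), closing the dihydrobenzofuran; the cis relationship is kinetic and both centres are set by the chiral carboxylate ligands.

**Step 6**
Reactants: 9 methyl (2R,3S)-cis ester
Product: 10 methyl (2R,3R)-6,7-bis(TBS-oxy)-2-(4-TBS-oxyphenyl)-2,3-dihydrobenzofuran-3-carboxylate (2,3-trans)
Conditions: DBU (cat.), dry toluene, 60 °C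
Reagents that add atoms: none
Why: Only C3–H alpha to the ester is acidic, so base epimerisation should relax the cis ester to the more stable trans ester while C2 keeps its configuration (the ring C2–O bond lies orthogonal to the enolate, which disfavours beta-elimination).

**Step 7**
Reactants: 10 methyl (2R,3R)-trans ester
Product: 11 [(2R,3S)-6,7-bis(TBS-oxy)-2-(4-TBS-oxyphenyl)-2,3-dihydrobenzofuran-3-yl]methanol (2,3-trans)
Conditions: i-Bu2AlH, CH2Cl2, −78 to 0 °C; Rochelle salt
Reagents that add atoms: none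
Why: Hydride reduction of the ester to the primary alcohol touches no stereocentre and should leave the aryl silyl ethers intact at low temperature.

**Step 8**
Reactants: 11 [(2R,3S)-6,7-bis(TBS-oxy)-2-(4-TBS-oxyphenyl)-2,3-dihydrobenzofuran-3-yl]methanol
Product: 14 (2S,3R)-7,8-bis(TBS-oxy)-2-(4-TBS-oxyphenyl)chroman-3-ol (2,3-trans), via mesylate 12 (not isolated), via phenonium mesylate 13 (not isolated)
Conditions: Ms2O, 2,6-lutidine, CH2Cl2, 0 °C; evaporate; then HFIP/H2O (4:1), 2,6-lutidine, 40 °C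
Reagents that add atoms: water O
Why: Ionisation of the primary mesylate is assisted by ring A, whose ipso carbon (the future C4a, activated by the ortho ring oxygen and the para silyloxy group) attacks the CH2 carbon from the rear to give a spiro-cyclopropane phenonium ion; water then opens the three-membered ring at the secondary carbon C3 anti to the departing aryl carbon, so the C3–aryl bond of the five-membered ring is exchanged for a CH2–aryl bond and the ring grows by one carbon. The closest known reaction type is aryl-assisted solvolysis with Wagner–Meerwein 1,2-aryl shift, as in 2-arylethyl and indan-1-ylmethyl sulfonates. The six-membered ring is not closed by a new cyclisation: it arises by a 3-exo-tet attack of the arene on CH2 followed by SN2-type opening of the C3–C4a bond of the cyclopropane. C2 is not touched and keeps its configuration, and the new C3–O bond forms with inversion at C3, which should turn the trans arrangement of aryl and CH2 in 11 into the trans arrangement of aryl and hydroxyl in 14 (2S,3R). The step needs water to enter at C3 and not at the primary carbon; the strain of the ring-fused cyclopropane and the greater cationic character of the secondary carbon favour C3, attack at CH2 only returns 11 for recycling, and direct SN2 at the mesylate is suppressed by the weakly nucleophilic, strongly ionising medium.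

**Step 9**
Reactants: 14 (2S,3R)-7,8-bis(TBS-oxy)-2-(4-TBS-oxyphenyl)chroman-3-ol
Product: 15 (2S,3R,4R)-4-(2-ethoxyethoxy)-7,8-bis(TBS-oxy)-2-(4-TBS-oxyphenyl)chroman-3-ol
Conditions: DDQ, 2-ethoxyethanol, CH2Cl2, rt
Reagents that add atoms: 2-ethoxyethanol CCOCCO
Why: DDQ should abstract hydride from C4 (benzylic, para to the 7-oxygen) and the cation is trapped by the alcohol, the known oxidative C4 alkoxylation of protected flavan-3-ols with a free 3-OH, which installs a chelating leaving group.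

**Step 10**
Reactants: 8 methyl 2-diazo-2-{3,4-bis(TBS-oxy)-2-[(4-TBS-oxyphenyl)methoxy]phenyl}acetate
Product: 16 methyl (2S,3R)-6,7-bis(TBS-oxy)-2-(4-TBS-oxyphenyl)-2,3-dihydrobenzofuran-3-carboxylate (2,3-cis, enantiomer of 9)
Conditions: Rh2(R-PTTL)4 (1 mol %), toluene, −60 °C
Reagents that add atoms: none
Why: The same intramolecular C–H insertion with the enantiomeric catalyst should give the mirror-image cis ester, both centres being catalyst-controlled.

**Step 11**
Reactants: 16 methyl (2S,3R)-cis ester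
Product: 17 [(2S,3S)-6,7-bis(TBS-oxy)-2-(4-TBS-oxyphenyl)-2,3-dihydrobenzofuran-3-yl]methanol (2,3-cis)
Conditions: i-Bu2AlH, CH2Cl2, −78 to 0 °C; Rochelle salt
Reagents that add atoms: none
Why: Ester reduction at low temperature should keep the kinetic cis arrangement, because no base is present to epimerise C3.

**Step 12**
Reactants: 17 [(2S,3S)-6,7-bis(TBS-oxy)-2-(4-TBS-oxyphenyl)-2,3-dihydrobenzofuran-3-yl]methanol
Product: 20 (2R,3R)-7,8-bis(TBS-oxy)-2-(4-TBS-oxyphenyl)chroman-3-yl acetate (2,3-cis), via mesylate 18 (not isolated), via phenonium mesylate 19 (not isolated)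
Conditions: Ms2O, 2,6-lutidine, CH2Cl2, 0 °C; evaporate; then AcOH, 2,6-lutidine, 50 °C
Reagents that add atoms: acetic acid CC(=O)O
Why: The same phenonium-ion ring expansion under buffered acetolysis should deliver acetate to C3 with inversion, so the cis-dihydrobenzofuran gives the 2,3-cis flavan-3-yl acetate with C2 unchanged.

**Step 13**
Reactants: 20 (2R,3R)-7,8-bis(TBS-oxy)-2-(4-TBS-oxyphenyl)chroman-3-yl acetate
Product: 22 (2R,3R,4R)-4-hydroxy-7,8-bis(TBS-oxy)-2-(4-TBS-oxyphenyl)chroman-3-yl acetate (2,3-cis-3,4-cis), via acetoxonium salt 21 (not isolated)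
Conditions: DDQ, 4 Å sieves, CH2Cl2, 0 °C to rt; then H2O/THF
Reagents that add atoms: water O
Why: DDQ oxidation at C4 gives a cation that the axial 3-acetoxy group should capture on its own face (neighbouring-group participation, Woodward-type cis-hydroxylation), and hydrolysis of the cis-fused acetoxonium ion through the hemiorthoester is expected to leave the axial ester on O3 and the equatorial 4-OH.

**Step 14**
Reactants: 15 (2S,3R,4R)-4-(2-ethoxyethoxy)-7,8-bis(TBS-oxy)-2-(4-TBS-oxyphenyl)chroman-3-ol; 22 (2R,3R,4R)-4-hydroxy-7,8-bis(TBS-oxy)-2-(4-TBS-oxyphenyl)chroman-3-yl acetate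
Product: 24 dimethylsilylene-bridged bis-flavan (O3 of the ent-oritin half to O4 of the teracacidin half), via chlorosilyl ether 23 (not isolated)
Conditions: 15, Me2SiCl2 (excess), Et3N, CH2Cl2, 0 °C; evaporate; then 22, imidazole, DMF, rt
Reagents that add atoms: dichlorodimethylsilane C[Si](C)(Cl)Cl
Why: Stepwise silylation of two secondary alcohols with a dichlorosilane (temporary silicon tether) should join the only free hydroxyl of each half, with no stereocentre involved.

**Step 15**
Reactants: 24 dimethylsilylene-bridged bis-flavan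
Product: 26 hexa-TBS ether of the target carrying a 3-acetate on the teracacidin half, via silyl ether 25 (not isolated)
Conditions: TMSOTf (cat.), 2,6-di-tert-butyl-4-methylpyridine, 4 Å sieves, CH2Cl2, −78 to −40 °C; then aq. NaHCO3/THF
Reagents that add atoms: none
Why: Proposed new method: TMSOTf should ionise the basic, bidentate 4-(2-ethoxyethoxy) group of the ent-oritin half in preference to the hindered, weakly basic silyl ether oxygen on C4 of the other half, and the C4 cation (stabilised by O1 and the 7-silyloxy group) is captured by that tethered oxygen through a five-membered ring that can only form on the face of the C3–O bond, so the new C4–O bond is 3,4-cis (4R); the silyl group then passes to the released alkoxide to give 25, which is hydrolysed on work-up. The closest known reaction type is silicon-tethered intramolecular aglycon delivery to glycosyl cations (cis-glycoside synthesis), together with untethered TMSOTf condensations of 4-alkoxyflavan-3-ols.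

**Step 16**
Reactants: 26 hexa-TBS ether 3-acetate
Product: 27 hexa-TBS ether of the target (both 3-OH free)
Conditions: i-Bu2AlH, CH2Cl2, −78 °C; Rochelle salt
Reagents that add atoms: none
Why: Reductive cleavage of the secondary acetate should spare the aryl silyl ethers and the bis-benzylic ether, and avoids base while the phenols are still masked.

**Step 17**
Reactants: 27 hexa-TBS ether of the target
Product: 28 CNP0241481.1 (target)
Conditions: Bu4NF, AcOH, THF, 0 °C to rt, argon
Reagents that add atoms: none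
Why: Fluoride buffered with acetic acid should remove the six aryl silyl groups near neutrality, which matters because the C4–O–C4 ether ionises under acid and is expelled through a quinone methide from a free 7-phenoxide under base.

**Compound list**
1 | 2-(2,3,4-trimethoxyphenyl)acetic acid | COc1ccc(CC(=O)O)c(OC)c1OC | starting material
2 | 2-(2,3,4-trihydroxyphenyl)acetic acid | OC(=O)Cc1ccc(O)c(O)c1O | intermediate
3 | 6,7-dihydroxybenzofuran-2(3H)-one | O=C1Cc2ccc(O)c(O)c2O1 | intermediate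
4 | 6,7-bis(TBS-oxy)benzofuran-2(3H)-one | O=C1Cc2ccc(O[Si](C)(C)C(C)(C)C)c(O[Si](C)(C)C(C)(C)C)c2O1 | intermediate
5 | [4-(TBS-oxy)phenyl]methanol | OCc1ccc(O[Si](C)(C)C(C)(C)C)cc1 | starting material
6 | methyl 2-[2-hydroxy-3,4-bis(TBS-oxy)phenyl]acetate | COC(=O)Cc1ccc(O[Si](C)(C)C(C)(C)C)c(O[Si](C)(C)C(C)(C)C)c1O | intermediate
7 | methyl 2-{3,4-bis(TBS-oxy)-2-[(4-TBS-oxyphenyl)methoxy]phenyl}acetate | COC(=O)Cc1ccc(O[Si](C)(C)C(C)(C)C)c(O[Si](C)(C)C(C)(C)C)c1OCc1ccc(O[Si](C)(C)C(C)(C)C)cc1 | intermediate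
8 | methyl 2-diazo-2-{3,4-bis(TBS-oxy)-2-[(4-TBS-oxyphenyl)methoxy]phenyl}acetate | COC(=O)C(=[N+]=[N-])c1ccc(O[Si](C)(C)C(C)(C)C)c(O[Si](C)(C)C(C)(C)C)c1OCc1ccc(O[Si](C)(C)C(C)(C)C)cc1 | intermediate
9 | methyl (2R,3S)-6,7-bis(TBS-oxy)-2-(4-TBS-oxyphenyl)-2,3-dihydrobenzofuran-3-carboxylate (cis) | COC(=O)[C@H]1c2ccc(O[Si](C)(C)C(C)(C)C)c(O[Si](C)(C)C(C)(C)C)c2O[C@H]1c1ccc(O[Si](C)(C)C(C)(C)C)cc1 | intermediate
10 | methyl (2R,3R)-6,7-bis(TBS-oxy)-2-(4-TBS-oxyphenyl)-2,3-dihydrobenzofuran-3-carboxylate (trans) | COC(=O)[C@@H]1c2ccc(O[Si](C)(C)C(C)(C)C)c(O[Si](C)(C)C(C)(C)C)c2O[C@H]1c1ccc(O[Si](C)(C)C(C)(C)C)cc1 | intermediate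
11 | [(2R,3S)-6,7-bis(TBS-oxy)-2-(4-TBS-oxyphenyl)-2,3-dihydrobenzofuran-3-yl]methanol (trans) | OC[C@@H]1c2ccc(O[Si](C)(C)C(C)(C)C)c(O[Si](C)(C)C(C)(C)C)c2O[C@H]1c1ccc(O[Si](C)(C)C(C)(C)C)cc1 | intermediate
12 | methanesulfonate of 11 | CS(=O)(=O)OC[C@@H]1c2ccc(O[Si](C)(C)C(C)(C)C)c(O[Si](C)(C)C(C)(C)C)c2O[C@H]1c1ccc(O[Si](C)(C)C(C)(C)C)cc1 | intermediate
13 | spiro-cyclopropane phenonium ion from 12, methanesulfonate salt | [O+]1=C2C(O[Si](C)(C)C(C)(C)C)=C(O[Si](C)(C)C(C)(C)C)C=C[C@@]23C[C@H]3[C@@H]1c1ccc(O[Si](C)(C)C(C)(C)C)cc1.CS(=O)(=O)[O-] | intermediate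
14 | (2S,3R)-7,8-bis(TBS-oxy)-2-(4-TBS-oxyphenyl)chroman-3-ol (2,3-trans) | C1c2ccc(O[Si](C)(C)C(C)(C)C)c(O[Si](C)(C)C(C)(C)C)c2O[C@@H](c2ccc(O[Si](C)(C)C(C)(C)C)cc2)[C@@H]1O | intermediate
15 | (2S,3R,4R)-4-(2-ethoxyethoxy)-7,8-bis(TBS-oxy)-2-(4-TBS-oxyphenyl)chroman-3-ol | CCOCCO[C@@H]1c2ccc(O[Si](C)(C)C(C)(C)C)c(O[Si](C)(C)C(C)(C)C)c2O[C@@H](c2ccc(O[Si](C)(C)C(C)(C)C)cc2)[C@@H]1O | intermediate
16 | methyl (2S,3R)-6,7-bis(TBS-oxy)-2-(4-TBS-oxyphenyl)-2,3-dihydrobenzofuran-3-carboxylate (cis) | COC(=O)[C@@H]1c2ccc(O[Si](C)(C)C(C)(C)C)c(O[Si](C)(C)C(C)(C)C)c2O[C@@H]1c1ccc(O[Si](C)(C)C(C)(C)C)cc1 | intermediate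
17 | [(2S,3S)-6,7-bis(TBS-oxy)-2-(4-TBS-oxyphenyl)-2,3-dihydrobenzofuran-3-yl]methanol (cis) | OC[C@@H]1c2ccc(O[Si](C)(C)C(C)(C)C)c(O[Si](C)(C)C(C)(C)C)c2O[C@@H]1c1ccc(O[Si](C)(C)C(C)(C)C)cc1 | intermediate
18 | methanesulfonate of 17 | CS(=O)(=O)OC[C@@H]1c2ccc(O[Si](C)(C)C(C)(C)C)c(O[Si](C)(C)C(C)(C)C)c2O[C@@H]1c1ccc(O[Si](C)(C)C(C)(C)C)cc1 | intermediate
19 | spiro-cyclopropane phenonium ion from 18, methanesulfonate salt | [O+]1=C2C(O[Si](C)(C)C(C)(C)C)=C(O[Si](C)(C)C(C)(C)C)C=C[C@@]23C[C@H]3[C@H]1c1ccc(O[Si](C)(C)C(C)(C)C)cc1.CS(=O)(=O)[O-] | intermediate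
20 | (2R,3R)-7,8-bis(TBS-oxy)-2-(4-TBS-oxyphenyl)chroman-3-yl acetate (2,3-cis) | C1c2ccc(O[Si](C)(C)C(C)(C)C)c(O[Si](C)(C)C(C)(C)C)c2O[C@H](c2ccc(O[Si](C)(C)C(C)(C)C)cc2)[C@@H]1OC(C)=O | intermediate
21 | cis-fused 2-methyl-1,3-dioxolan-2-ylium (acetoxonium) ion on C3/C4 of 20, salt of the DDQ hydroquinone monoanion | CC1=[O+][C@@H]2c3ccc(O[Si](C)(C)C(C)(C)C)c(O[Si](C)(C)C(C)(C)C)c3O[C@H](c3ccc(O[Si](C)(C)C(C)(C)C)cc3)[C@@H]2O1.[O-]c1c(Cl)c(Cl)c(O)c(C#N)c1C#N | intermediate
22 | (2R,3R,4R)-4-hydroxy-7,8-bis(TBS-oxy)-2-(4-TBS-oxyphenyl)chroman-3-yl acetate (all-cis) | O[C@@H]1c2ccc(O[Si](C)(C)C(C)(C)C)c(O[Si](C)(C)C(C)(C)C)c2O[C@H](c2ccc(O[Si](C)(C)C(C)(C)C)cc2)[C@@H]1OC(C)=O | intermediate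
23 | 3-O-(chlorodimethylsilyl) ether of 15 | CCOCCO[C@@H]1c2ccc(O[Si](C)(C)C(C)(C)C)c(O[Si](C)(C)C(C)(C)C)c2O[C@@H](c2ccc(O[Si](C)(C)C(C)(C)C)cc2)[C@@H]1O[Si](C)(C)Cl | intermediate
24 | dimethylsilylene-bridged bis-flavan: O3 of 15 and O4 of 22 joined through SiMe2 | CCOCCO[C@@H]1c2ccc(O[Si](C)(C)C(C)(C)C)c(O[Si](C)(C)C(C)(C)C)c2O[C@@H](c2ccc(O[Si](C)(C)C(C)(C)C)cc2)[C@@H]1O[Si](C)(C)O[C@@H]1c2ccc(O[Si](C)(C)C(C)(C)C)c(O[Si](C)(C)C(C)(C)C)c2O[C@H](c2ccc(O[Si](C)(C)C(C)(C)C)cc2)[C@@H]1OC(C)=O | intermediate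
25 | 4-O-4 ether with (2-ethoxyethoxy)dimethylsilyl on O3 of the ent-oritin half and acetyl on O3 of the teracacidin half | CC(C)(C)[Si](C)(C)Oc1ccc([C@H]2Oc3c(ccc(O[Si](C)(C)C(C)(C)C)c3O[Si](C)(C)C(C)(C)C)[C@@H](O[C@@H]3c4ccc(O[Si](C)(C)C(C)(C)C)c(O[Si](C)(C)C(C)(C)C)c4O[C@@H](c4ccc(O[Si](C)(C)C(C)(C)C)cc4)[C@@H]3O[Si](C)(C)OCCOCC)[C@H]2OC(C)=O)cc1 | intermediate
26 | hexa-TBS ether of the target, 3-acetate on the (2R,3R,4R) half | CC(C)(C)[Si](C)(C)Oc1ccc([C@H]2Oc3c(ccc(O[Si](C)(C)C(C)(C)C)c3O[Si](C)(C)C(C)(C)C)[C@@H](O[C@@H]3c4ccc(O[Si](C)(C)C(C)(C)C)c(O[Si](C)(C)C(C)(C)C)c4O[C@@H](c4ccc(O[Si](C)(C)C(C)(C)C)cc4)[C@@H]3O)[C@H]2OC(C)=O)cc1 | intermediate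
27 | hexa-TBS ether of the target | CC(C)(C)[Si](C)(C)Oc1ccc([C@H]2Oc3c(ccc(O[Si](C)(C)C(C)(C)C)c3O[Si](C)(C)C(C)(C)C)[C@@H](O[C@@H]3c4ccc(O[Si](C)(C)C(C)(C)C)c(O[Si](C)(C)C(C)(C)C)c4O[C@@H](c4ccc(O[Si](C)(C)C(C)(C)C)cc4)[C@@H]3O)[C@H]2O)cc1 | intermediate
28 | CNP0241481.1: (2R,3R,4R)-flavan-3,7,8,4'-tetrol 4-yl (2S,3R,4R)-flavan-3,7,8,4'-tetrol 4-yl ether | Oc1ccc([C@H]2Oc3c(ccc(O)c3O)[C@@H](O[C@@H]3c4ccc(O)c(O)c4O[C@@H](c4ccc(O)cc4)[C@@H]3O)[C@H]2O)cc1 | target

**Total step count:** 17. **Longest linear sequence:** 13 steps (steps 1–9, then 14–17).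

**Steps most likely to fail**

1. Step 15 (tethered ether closure). What may go wrong: ionisation on the wrong side of the tether (the C4–O bond of the teracacidin half), or proton loss from the C4 cation before the tethered oxygen arrives. Fallback with known chemistry, without the tether: it sets out from 15 and 22 (step 14 is omitted) and comes back at 26. TMSOTf-promoted substitution of the 2-ethoxyethoxy group of 15 by the free 4-OH of 22 (22 in excess, CH2Cl2, −78 °C), the established way to join 4-alkoxyflavan-3-ols to nucleophiles, should give the ether as a mixture of C4 epimers in the ent-oritin half, from which the 3,4-cis epimer 26 is separated by chromatography. This fallback makes no new compound (F0).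

2. Step 8 (key ring expansion). What may go wrong: capture of the phenonium ion at the primary carbon, which returns the unrearranged alcohol, or uncontrolled proton loss. Fallback: it sets out from mesylate 12 and comes back at 14. Warming 12 with 2,6-lutidine in dry HFIP (no water) should let the phenonium ion lose a proton from the CH2 carbon as the C3–aryl bond breaks, still a ring expansion by 1,2-aryl shift, giving (2R)-7,8-bis(TBS-oxy)-2-(4-TBS-oxyphenyl)-2H-chromene F1. Hydroboration–oxidation (BH3·THF, then NaBO3·4H2O) should place boron at C3 anti to the 2-aryl group and give the 2,3-trans alcohol 14.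

3. Step 13 (cis-hydroxylation at C4). What may go wrong: attack of water on the C4 cation from the face opposite the acetoxy group before the ester participates (3,4-trans alcohol), or acyl migration between O3 and O4. Fallback: it sets out from 20 and comes back at 22. DDQ in excess in wet dioxane should oxidise C4 through the alcohol to (2R,3S)-3-acetoxy-7,8-bis(TBS-oxy)-2-(4-TBS-oxyphenyl)chroman-4-one F2. NaBH4 with CeCl3 at −78 °C should then deliver hydride anti to the axial 3-acetoxy group, the usual course for 2,3-cis-dihydroflavonols, giving the all-cis alcohol 22.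

**Further compounds**
F0 | step 15 | none | none
F1 | step 8 | (2R)-7,8-bis(TBS-oxy)-2-(4-TBS-oxyphenyl)-2H-chromene | C1=C[C@H](c2ccc(O[Si](C)(C)C(C)(C)C)cc2)Oc2c(O[Si](C)(C)C(C)(C)C)c(O[Si](C)(C)C(C)(C)C)ccc12
F2 | step 13 | (2R,3S)-3-acetoxy-7,8-bis(TBS-oxy)-2-(4-TBS-oxyphenyl)chroman-4-one (2,3-cis) | O=C1c2ccc(O[Si](C)(C)C(C)(C)C)c(O[Si](C)(C)C(C)(C)C)c2O[C@H](c2ccc(O[Si](C)(C)C(C)(C)C)cc2)[C@@H]1OC(C)=O
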